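**Retrosynthetic overview**
1. Numbering: C1–C3 (CH2)3, C4 C(CH3)OH, C5 CH–OAng, C6 CH–O(lactone), C7 CH, C8 CHOH, C9 C=O, C10 CHCH3; lactone carbons C11 (=C13H2) and C12. The plan rests on the 1,6-relation of the C4 carbinol carbon and the C9 ketone carbon across the ten-membered ring. A C4–C9 bond divides that ring into ring A (C4–C5–C6–C7–C8–C9) and ring B (C9–C10–C1–C2–C3–C4) of a decalin, whose fusion diol is a masked 4,9-dione.
2. Endgame disconnections: O8–Si; C11=C13 (Horner–Wadsworth–Emmons reaction of a C11 phosphonate with CH2O); the O5 angelate; C4–CH3 (chelate-controlled MeMgBr addition to the C4 ketone).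
3. Key disconnection: cyclodecane-4,9-dione ⇒ cis-decalin-4,9-diol (anodic C4–C9 fission) ⇒ Δ4(9)-octalin (OsO4).
4. Ring A carries 5α-O, 6β-O, 7α-C and 8β-O, all trans. The lactone comes from malonate opening of a 6β,7β-epoxide at C7, C8 from a CBS reduction, and C5 from a Luche reduction followed by Mitsunobu inversion of an epoxy enedione. The epoxide is tied to C10 by convex-face epoxidation of the cis-fused Diels–Alder adduct of benzoquinone and (E)-piperylene, after which C4–C9 is dehydrogenated.
5. Order of rings: ring A (the quinone) → ring B (Diels–Alder) → γ-lactone → ten-membered ring (by cleavage of the A/B fusion bond).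

Key step: step 15

Convention: the target numbering is kept for every intermediate. β is the face of the bicycle that carries O6, and α is the opposite face.
Remark: C11 in 17, 20–25 and 27 is readily epimerised. It is written without configuration and becomes trigonal in step 19.
Assumption: the (S)-diphenylprolinol-derived oxazaborolidinium ion is taken to expose the quinone face that leads to 3. If the sense of induction is the opposite, the catalyst from (R)-diphenylprolinol is used and nothing else changes.

**Step 1**
Reactants: 1 1,4-benzoquinone; 2 (E)-1,3-pentadiene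
Product: 3 (4aS,5S,8aR)-5-methyl-4a,5,8,8a-tetrahydronaphthalene-1,4-dione (cis-fused endo adduct; H4, H9, H10 β, C10 methyl α)
Conditions: oxazaborolidinium triflimide from (S)-α,α-diphenylprolinol, o-tolylboronic acid and Tf2NH (20 mol %), CH2Cl2, −78 °C
Reagents that add atoms: none
Why: Catalytic enantioselective Diels–Alder reaction of a quinone: the E-diene adds endo, which places H4, H9 and H10 on one face and the methyl group on the other, and the chiral boron Lewis acid bound to one carbonyl oxygen shields one quinone face, so that C10 is set as S and ring B is closed on ring A.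

**Step 2**
Reactants: 3 Diels–Alder adduct
Product: 4 cis-fused 6β,7β-epoxy-10α-methyl-4βH,9βH-octal-1-ene-5,8-dione
Conditions: 30% H2O2, Na2CO3, acetone–H2O, 0 °C, short contact
Reagents that add atoms: hydrogen peroxide, OO
Why: Weitz–Scheffer epoxidation: hydroperoxide adds to the electron-poor C6=C7 bond (the isolated C1=C2 bond is inert to a nucleophilic oxidant) from the convex face of the folded cis-bicycle, the face of H4 and H9, so the oxirane is β and thereby anti to the α methyl group at C10, a relation that a flat quinone could not transmit.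

**Step 3**
Reactants: 4 epoxy adduct
Product: 5 cis-fused 6β,7β-epoxy-10α-methyl-4βH,9βH-decalin-5,8-dione
Conditions: H2 (1 atm), RhCl(PPh3)3 (5 mol %), benzene–EtOH, rt
Reagents that add atoms: none
Why: Homogeneous hydrogenation saturates only the unhindered cis-disubstituted C1=C2 alkene and leaves the epoxy ketone untouched; no stereocentre is formed.

**Step 4**
Reactants: 5 saturated epoxy dione
Product: 8 6β,7β-epoxy-10α-methyl-Δ4(9)-octalin-5,8-dione, via silyl enol ether 6 (not isolated), via 4β-bromo dione 7 (not isolated)
Conditions: TMSOTf (1.1 equiv), Et3N (4 equiv), CH2Cl2, 0 °C; NBS (1.05 equiv), 0 °C; then rt, brief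
Reagents that add atoms: trimethylsilyl trifluoromethanesulfonate, C[Si](C)(C)OS(=O)(=O)C(F)(F)F (silyl group of 6); N-bromosuccinimide, O=C1CCC(=O)N1Br (bromine of 7)
Why: Soft enolisation, bromination of the silyl enol ether at the ring-fusion carbon and E1cB loss of HBr through the enolate of the second ketone can only give the C4=C9 enedione (whichever carbonyl enolises first), so ring A is flattened without touching C6, C7 or C10.

**Step 5**
Reactants: 8 epoxy enedione
Product: 9 5β-hydroxy-6β,7β-epoxy-10α-methyl-Δ4(9)-octalin-8-one
Conditions: NaBH4 (0.5 equiv), CeCl3·7H2O, MeOH, −78 °C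
Reagents that add atoms: none
Why: Luche reduction: the C8 carbonyl is screened on its α face by the pseudoaxial C10 methyl group and on its β face by the oxirane, so the C5 carbonyl reacts first, and hydride reaches it anti to the oxirane to give the 5β (cis-epoxy) alcohol.

**Step 6**
Reactants: 9 5β-alcohol
Product: 10 5α-(4-nitrobenzoyloxy)-6β,7β-epoxy-10α-methyl-Δ4(9)-octalin-8-one
Conditions: 4-nitrobenzoic acid, PPh3, DIAD, THF, 0 °C → rt
Reagents that add atoms: 4-nitrobenzoic acid, OC(=O)c1ccc(cc1)[N+](=O)[O-]
Why: Mitsunobu reaction: SN2 displacement of the oxyphosphonium ion by the carboxylate from the open α face inverts C5 to its final configuration, ionisation being disfavoured by the conjugated C8 ketone.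

**Step 7**
Reactants: 10 5α-ester
Product: 11 5α-hydroxy-6β,7β-epoxy-10α-methyl-Δ4(9)-octalin-8-one
Conditions: K2CO3 (0.2 equiv), MeOH, 0 °C
Reagents that add atoms: none
Why: Carbonate-catalysed transesterification of the activated aryl ester is fast at 0 °C, cleaves only the acyl–oxygen bond and so keeps the C5 configuration, and is stopped before Payne migration of the trans-epoxy alcohol can set in.

**Step 8**
Reactants: 11 5α-alcohol
Product: 12 5α-(methoxymethoxy)-6β,7β-epoxy-10α-methyl-Δ4(9)-octalin-8-one
Conditions: MOMCl, iPr2NEt, CH2Cl2, 0 °C → rt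
Reagents that add atoms: chloromethyl methyl ether, COCCl
Why: Standard O-alkylation with an amine base installs at O5 the acetal that blocks Payne migration in step 11, caps the C4–C5 glycol in step 15 and serves as the chelating group in step 16.

**Step 9**
Reactants: 12 MOM ether enone
Product: 13 5α-(methoxymethoxy)-6β,7β-epoxy-10α-methyl-Δ4(9)-octalin-8β-ol (8R)
Conditions: (R)-2-methyl-CBS-oxazaborolidine (0.5 equiv), BH3·SMe2 (1 equiv), toluene, −30 °C; MeOH quench
Reagents that add atoms: none
Why: Corey–Bakshi–Shibata reduction: with the tetrasubstituted alkenyl carbon C9 as the large flank and the oxirane carbon C7 as the small one, the (R)-catalyst delivers hydride to the α face, which is also the face anti to the oxirane oxygen that lies closest to the attack trajectory, and sets C8 as the β alcohol, trans to the C10 methyl group.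

**Step 10**
Reactants: 13 8β-alcohol
Product: 14 8β-(tert-butyldimethylsilyloxy)-5α-(methoxymethoxy)-6β,7β-epoxy-10α-methyl-Δ4(9)-octalin
Conditions: TBSOTf, 2,6-lutidine, CH2Cl2, −78 °C
Reagents that add atoms: tert-butyldimethylsilyl trifluoromethanesulfonate, CC(C)(C)[Si](C)(C)OS(=O)(=O)C(F)(F)F
Why: Silylation with the triflate at low temperature covers the hindered O8 with a bulky, non-chelating group that keeps Mg away from the C9 ketone in step 16 and closes the C8–C9 glycol to oxidation in step 15.

**Step 11**
Reactants: 14 protected epoxide; 15 dimethyl malonate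
Product: 17 11-methoxycarbonyl trans-fused γ-lactone of the octalin, via hydroxy malonate 16 (not isolated)
Conditions: 15 (5 equiv), NaH (4.5 equiv), DME, 85 °C; AcOH quench
Reagents that add atoms: none
Why: SN2 opening of the epoxide by malonate followed by lactonisation of the C6 alkoxide: the nucleophile has to enter on the α face, where C6 is screened by the neighbouring α-OMOM group while C7 lies next to a β ether, and attack at C7 is the trans-diaxial (Fürst–Plattner) mode of the half-chair with pseudoaxial allylic ethers, so inversion at C7 gives the 7α C–C bond and the 6β,7α trans-fused lactone.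

**Step 12**
Reactants: 17 ester lactone
Product: 18 trans-fused butyrolactone of the octalin (5α-OMOM, 8β-OTBS, 10α-methyl)
Conditions: LiCl, H2O, DMSO, 140 °C
Reagents that add atoms: none
Why: Krapcho dealkoxycarbonylation removes the activating ester under neutral conditions that spare the lactone, the acetal and the silyl ether.

**Step 13**
Reactants: 18 lactone
Product: 20 11-(diethoxyphosphoryl) lactone of the octalin, via ketene acetal phosphate 19 (not isolated)
Conditions: LiN(iPr)2 (1.1 equiv), THF, −78 °C; ClP(O)(OEt)2; LiN(iPr)2 (2.2 equiv), −78 °C → rt; AcOH quench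
Reagents that add atoms: diethyl chlorophosphate, CCOP(=O)(Cl)OCC
Why: O-Phosphorylation of the lactone enolate and base-induced 1,3-migration of phosphorus from oxygen to carbon (vinyl phosphate to phosphonate rearrangement) place the olefination handle on C11 while no ketone is present, because enolate chemistry on the lactone after step 15 would deprotonate the more acidic C9 ketone and scramble C10.

**Step 14**
Reactants: 20 phosphono lactone octalin
Product: 22 cis-decalin-4β,9β-diol carrying the trans-fused 11-phosphono lactone, via cyclic osmate ester 21 (not isolated)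
Conditions: OsO4 (1.1 equiv), pyridine, rt; then aq NaHSO3
Reagents that add atoms: osmium tetroxide, O=[Os](=O)(=O)=O
Why: Stoichiometric syn-dihydroxylation of the only alkene through a [3+2] osmate ester: the trans-fused lactone holds the C5 and C8 ethers pseudoequatorial and the pseudoaxial C10 methyl group blocks the α face, so the 4β,9β-diol should form, although either cis-diol would serve because both centres vanish in step 15.

**Step 15**
Reactants: 22 cis-decalin-4,9-diol
Product: 23 cyclodecane-4,9-dione carrying the trans-fused 11-phosphono lactone (5-OMOM, 8-OTBS, 10-methyl; C5, C6, C7, C8, C10 as in the target)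
Conditions: undivided cell, graphite anode, Pt cathode, Et4NOTs (0.1 M), MeOH, constant current (10 mA cm−2, ca. 3 F mol−1), 10 °C
Reagents that add atoms: none
Why: Electron transfer from one of the tertiary carbinol oxygens of 22 to the carbon anode gives an oxygen-centred radical cation that loses a proton and undergoes β-scission of the fully substituted C4–C9 bond to one ketone and a tertiary α-hydroxyalkyl radical, which is oxidised at once and deprotonated to the second ketone, while methanol is reduced to H2 at the cathode so that the bulk solution stays neutral. The closest known reaction type is the constant-current anodic cleavage of 1,2-diols to dicarbonyl compounds in methanol/Et4NOTs, the electrochemical counterpart of the Criegee and Malaprade glycol fissions, which opens decalin-9,10-diols to cyclodecane-1,6-diones and accepts cis- and trans-diols alike. The ten-membered ring is not closed by bond formation but appears by fragmentation of the zero-atom bridge common to rings A and B (ring expansion of the bicyclo[4.4.0]decane), so no medium-ring cyclisation has to be paid for. No stereocentre is created: C4 and C9 become trigonal, and C5, C6, C7, C8 and C10 are carried over unchanged because the cold, neutral medium does not enolise the new ketones. The selectivity needed is scission of C4–C9 in preference to C4–C5 and C8–C9 and to oxidation elsewhere; it is secured because 22 holds a single free 1,2-diol (O5 is capped as an acetal, O8 as a silyl ether), because only C4–C9 scission gives a tertiary ketyl-type radical and releases the strain of two adjacent fully substituted carbons, and because the lactone and the phosphonate are oxidised only at much higher potential.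

**Step 16**
Reactants: 23 4,9-dione
Product: 24 (4R)-4-hydroxy-4-methyl-9-ketone (5-OMOM, 8-OTBS, 11-phosphono lactone)
Conditions: MeMgBr (3.5 equiv), THF, −78 °C; aq NH4Cl
Reagents that add atoms: methylmagnesium bromide, C[Mg]Br
Why: Chelation-controlled Grignard addition (Cram chelate model): after one equivalent has deprotonated C11 and so protected the lactone as its enolate, Mg bridges the C4 carbonyl oxygen and O5 of the acetal, which activates C4 over the C9 ketone that is flanked by two branched carbons and a non-chelating silyl ether, and methyl enters from the side of H5, the outer face of the ring, to give (4R).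

**Step 17**
Reactants: 24 tertiary alcohol
Product: 25 4,5-diol (8-OTBS, 9-ketone, 11-phosphono lactone)
Conditions: MgBr2·OEt2 (5 equiv), n-BuSH (5 equiv), Et2O, rt
Reagents that add atoms: none
Why: Lewis acid/thiol cleavage of the acetal: Mg held between O4 and O5 breaks the O5–CH2 bond and the thiol captures the methoxymethyl cation, so no oxocarbenium ion remains on O5 to close a methylene acetal onto the tertiary alcohol, and the silyl ether survives.

**Step 18**
Reactants: 25 4,5-diol; 26 angelic acid ((Z)-2-methylbut-2-enoic acid)
Product: 27 5-O-angelate (4-OH, 8-OTBS, 9-ketone, 11-phosphono lactone)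
Conditions: 26, 2,4,6-trichlorobenzoyl chloride, Et3N, toluene, rt; then 25, 80 °C
Reagents that add atoms: none
Why: Yamaguchi-type esterification through the mixed anhydride without a nucleophilic catalyst acylates the secondary O5 in preference to the tertiary O4 and avoids the addition–elimination path that isomerises angelate to tiglate, so the Z geometry of 26 is kept.

**Step 19**
Reactants: 27 phosphono lactone angelate
Product: 28 8-O-TBS ether of the target (α-methylene lactone)
Conditions: 37% aq HCHO, K2CO3, THF, 0 °C
Reagents that add atoms: formaldehyde, C=O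
Why: Horner–Wadsworth–Emmons olefination: the C11–H between the phosphoryl and lactone carbonyl groups is by far the most acidic site, so carbonate deprotonates it selectively in the presence of the C9 ketone, and formaldehyde converts C11 into the exocyclic C11=C13 methylene group.

**Step 20**
Reactants: 28 silyl ether
Product: 29 target CNP0311008.1 (4R,5S,6R,7S,8S,10S)
Conditions: HF·pyridine, pyridine, THF, 0 °C → rt
Reagents that add atoms: none
Why: Fluoride-mediated desilylation under buffered acidic conditions frees O8 without base, which protects the α-ketol, the C10 centre, the angelate and the Michael acceptor.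

**Compound list**
1 | 1,4-benzoquinone | O=C1C=CC(=O)C=C1 | starting material
2 | (E)-1,3-pentadiene | C/C=C/C=C | starting material
3 | (4aS,5S,8aR)-5-methyl-4a,5,8,8a-tetrahydronaphthalene-1,4-dione | O=C1C=CC(=O)[C@H]2[C@@H](C)C=CC[C@@H]12 | intermediate
4 | cis-fused 6β,7β-epoxy-10α-methyl-4βH,9βH-octal-1-ene-5,8-dione | O=C1[C@@H]2O[C@@H]2C(=O)[C@H]3[C@@H](C)C=CC[C@@H]13 | intermediate
5 | cis-fused 6β,7β-epoxy-10α-methyl-4βH,9βH-decalin-5,8-dione | O=C1[C@@H]2O[C@@H]2C(=O)[C@H]3[C@@H](C)CCC[C@@H]13 | intermediate
6 | 5-(trimethylsilyloxy)-Δ4(5) enol ether of 5 | C[Si](C)(C)OC1=C2CCC[C@H](C)[C@@H]2C(=O)[C@H]3O[C@@H]13 | intermediate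
7 | 4β-bromo-6β,7β-epoxy-10α-methyl-9βH-decalin-5,8-dione | O=C1[C@@H]2O[C@@H]2C(=O)[C@H]3[C@@H](C)CCC[C@@]13Br | intermediate
8 | 6β,7β-epoxy-10α-methyl-Δ4(9)-octalin-5,8-dione | O=C1[C@@H]2O[C@@H]2C(=O)C3=C1CCC[C@@H]3C | intermediate
9 | 5β-hydroxy-6β,7β-epoxy-10α-methyl-Δ4(9)-octalin-8-one | O[C@@H]1[C@@H]2O[C@@H]2C(=O)C3=C1CCC[C@@H]3C | intermediate
10 | 5α-(4-nitrobenzoyloxy)-6β,7β-epoxy-10α-methyl-Δ4(9)-octalin-8-one | O=C(O[C@H]1[C@@H]2O[C@@H]2C(=O)C3=C1CCC[C@@H]3C)c4ccc(cc4)[N+](=O)[O-] | intermediate
11 | 5α-hydroxy-6β,7β-epoxy-10α-methyl-Δ4(9)-octalin-8-one | O[C@H]1[C@@H]2O[C@@H]2C(=O)C3=C1CCC[C@@H]3C | intermediate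
12 | 5α-(methoxymethoxy)-6β,7β-epoxy-10α-methyl-Δ4(9)-octalin-8-one | COCO[C@H]1[C@@H]2O[C@@H]2C(=O)C3=C1CCC[C@@H]3C | intermediate
13 | 5α-(methoxymethoxy)-6β,7β-epoxy-10α-methyl-Δ4(9)-octalin-8β-ol | COCO[C@H]1[C@@H]2O[C@@H]2[C@H](O)C3=C1CCC[C@@H]3C | intermediate
14 | 8β-(tert-butyldimethylsilyloxy)-5α-(methoxymethoxy)-6β,7β-epoxy-10α-methyl-Δ4(9)-octalin | COCO[C@H]1[C@@H]2O[C@@H]2[C@H](O[Si](C)(C)C(C)(C)C)C3=C1CCC[C@@H]3C | intermediate
15 | dimethyl malonate | COC(=O)CC(=O)OC | starting material
16 | dimethyl 2-(6β-hydroxy-5α-MOMO-8β-TBSO-10α-methyl-Δ4(9)-octalin-7α-yl)malonate | COC(=O)C(C(=O)OC)[C@H]1[C@H](O[Si](C)(C)C(C)(C)C)C2=C(CCC[C@@H]2C)[C@@H](OCOC)[C@@H]1O | intermediate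
17 | 11-methoxycarbonyl 6β,7α-trans-fused γ-lactone of the Δ4(9)-octalin | O=C1C(C(=O)OC)[C@H]2[C@H](O[Si](C)(C)C(C)(C)C)C3=C(CCC[C@@H]3C)[C@@H](OCOC)[C@@H]2O1 | intermediate
18 | 6β,7α-trans-fused butyrolactone of the Δ4(9)-octalin | O=C1C[C@H]2[C@H](O[Si](C)(C)C(C)(C)C)C3=C(CCC[C@@H]3C)[C@@H](OCOC)[C@@H]2O1 | intermediate
19 | ketene acetal diethyl phosphate of 18 | CCOP(=O)(OCC)OC1=C[C@H]2[C@H](O[Si](C)(C)C(C)(C)C)C3=C(CCC[C@@H]3C)[C@@H](OCOC)[C@@H]2O1 | intermediate
20 | 11-(diethoxyphosphoryl) lactone of the Δ4(9)-octalin | O=C1C(P(=O)(OCC)OCC)[C@H]2[C@H](O[Si](C)(C)C(C)(C)C)C3=C(CCC[C@@H]3C)[C@@H](OCOC)[C@@H]2O1 | intermediate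
21 | cyclic 4β,9β-osmate ester of 20 (hexavalent osmium, pyridine ligands omitted) | O=C1C(P(=O)(OCC)OCC)[C@H]2[C@H](O[Si](C)(C)C(C)(C)C)[C@@]3(O4)[C@@H](C)CCC[C@@]3(O[Os]4(=O)=O)[C@@H](OCOC)[C@@H]2O1 | intermediate
22 | cis-decalin-4β,9β-diol with trans-fused 11-phosphono butyrolactone (key precursor) | O=C1C(P(=O)(OCC)OCC)[C@H]2[C@H](O[Si](C)(C)C(C)(C)C)[C@@]3(O)[C@@H](C)CCC[C@@]3(O)[C@@H](OCOC)[C@@H]2O1 | intermediate
23 | cyclodecane-4,9-dione with trans-fused 11-phosphono butyrolactone (key product) | O=C1C(P(=O)(OCC)OCC)[C@H]2[C@H](O[Si](C)(C)C(C)(C)C)C(=O)[C@@H](C)CCCC(=O)[C@@H](OCOC)[C@@H]2O1 | intermediate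
24 | (4R)-4-hydroxy-4-methyl-9-ketone, 5-OMOM, 8-OTBS | O=C1C(P(=O)(OCC)OCC)[C@H]2[C@H](O[Si](C)(C)C(C)(C)C)C(=O)[C@@H](C)CCC[C@@](C)(O)[C@@H](OCOC)[C@@H]2O1 | intermediate
25 | 4,5-diol, 8-OTBS, 9-ketone | O=C1C(P(=O)(OCC)OCC)[C@H]2[C@H](O[Si](C)(C)C(C)(C)C)C(=O)[C@@H](C)CCC[C@@](C)(O)[C@@H](O)[C@@H]2O1 | intermediate
26 | angelic acid | C/C=C(/C)C(=O)O | starting material
27 | 5-O-angelate, 8-OTBS, 11-phosphono lactone | O=C1C(P(=O)(OCC)OCC)[C@H]2[C@H](O[Si](C)(C)C(C)(C)C)C(=O)[C@@H](C)CCC[C@@](C)(O)[C@@H](OC(=O)/C(C)=C\C)[C@@H]2O1 | intermediate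
28 | 8-O-TBS ether of the target | C=C1C(=O)O[C@@H]2[C@@H]1[C@H](O[Si](C)(C)C(C)(C)C)C(=O)[C@@H](C)CCC[C@@](C)(O)[C@H]2OC(=O)/C(C)=C\C | intermediate
29 | CNP0311008.1 | C=C1C(=O)O[C@@H]2[C@@H]1[C@H](O)C(=O)[C@@H](C)CCC[C@@](C)(O)[C@H]2OC(=O)/C(C)=C\C | target

Total step count: 20. Longest linear sequence: 20 steps (1 → 29).

**Three steps most likely to fail**

Step 15 (anodic cleavage). Chemoselectivity at the anode may be lost in three ways: scission of the glycol mono-ether bonds C4–C5 or C8–C9, oxidation of the acetal C–H bonds, or transannular aldol closure of the new 1,6-dione in the acidic and basic layers at the electrodes. The fallback bypasses both the diol and the electron transfer. It sets out from 20. Ozone (CH2Cl2, −78 °C) should add to the tetrasubstituted C4=C9 bond. The carbonyl oxide and ketone, held together by both chains, should then recombine to the bridged secondary ozonide F1. Reduction with Me2S gives the dione, and the route is rejoined at 23.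

Step 14 (osmylation). The tetrasubstituted alkene, with three substituted allylic carbons around it, may be osmylated very slowly, or the crowded osmate ester may resist hydrolysis. The fallback replaces the [3+2] addition by the sterically less demanding oxygen-atom transfer. It sets out from 20. m-Chloroperbenzoic acid (NaHCO3, CH2Cl2, 0 °C) should give the 4β,9β-epoxide F2 from the face anti to the C10 methyl group. HClO4 (cat.) in THF–H2O should open it to the trans-4α,9β-diol F3, drawn for attack of water at C4; the other regiochemistry is equally useful. The anodic fission needs no cyclic ester, so F3 is electrolysed under the conditions of step 15, and the route is rejoined at 23.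

Step 11 (malonate opening). SN2 attack at an oxirane carbon flanked by two bulky, inductively deactivating ethers may be too slow at a tolerable temperature. Forcing it may erode the C7/C6 regioselectivity or allow silyl migration from O8 to O6. The fallback uses Lewis acid activation and a slim sp-hybridised acetate equivalent in place of the stabilised enolate. It sets out from 14. LiC≡COEt and BF3·OEt2 (THF, −78 °C) should give the 7α-(ethoxyethynyl)-6β-alcohol F4. Pyridinium p-toluenesulfonate in wet THF protonates the ynol ether, O6 closes on the resulting ketenium carbon and ethanol is lost. The route is rejoined at 18, without 17 and without step 12.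

**Further compounds**
F1 | step 15 | bridged secondary ozonide of 20 (C4–O–C9 and C4–O–O–C9) | O=C1C(P(=O)(OCC)OCC)[C@H]2[C@H](O[Si](C)(C)C(C)(C)C)C3(OO4)[C@@H](C)CCCC4(O3)[C@@H](OCOC)[C@@H]2O1
F2 | step 14 | 4β,9β-epoxide of 20 | O=C1C(P(=O)(OCC)OCC)[C@H]2[C@H](O[Si](C)(C)C(C)(C)C)[C@@]3(O4)[C@@H](C)CCC[C@@]34[C@@H](OCOC)[C@@H]2O1
F3 | step 14 | trans-4α,9β-diol corresponding to 22 | O=C1C(P(=O)(OCC)OCC)[C@H]2[C@H](O[Si](C)(C)C(C)(C)C)[C@@]3(O)[C@@H](C)CCC[C@]3(O)[C@@H](OCOC)[C@@H]2O1
F4 | step 11 | 7α-(ethoxyethynyl)-5α-MOMO-8β-TBSO-10α-methyl-Δ4(9)-octalin-6β-ol | CCOC#C[C@H]1[C@H](O[Si](C)(C)C(C)(C)C)C2=C(CCC[C@@H]2C)[C@@H](OCOC)[C@@H]1O
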